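## The problem

- Compound 24 is a cis-fused bicycle. A γ-lactone (ring B: O1–C2(=O)–C3–C3a–C7a) shares the C3a–C7a bond with a cyclohexenone (ring A: C3a–C4–C5(=O)–C6=C7–C7a). The all-carbon quaternary atom C3a carries a (2E,6E)-farnesyl chain (C1′–C12′). This numbering is used for every intermediate.
- There are only two stereocentres, (3aR,7aR), and they are neighbours. A five-membered ring on a six-membered ring closes cis almost by default, so either centre can dictate the other. The real difficulty is the absolute configuration of C3a, whose four ligands are three CH2 groups and one CH.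
- The chain holds three trisubstituted alkenes, two of them of defined E geometry, that are more nucleophilic than anything in the core. They would not survive peracids, ketene equivalents or strong Brønsted and Lewis acids, so either the chemistry or the moment of chain attachment is restricted.
- The γ-acyloxy enone is the second fragile unit. C7a–H is vinylogously acidic and O1 is an allylic carboxylate, so base, reducing metals and zerovalent palladium should be kept away from it, and it should appear last.
- C5 has to stay distinguishable from C2, and unsaturation must be placed at C6–C7 only. The structure helps here: C3a has no hydrogen, so the C4 side of the ketone cannot be dehydrogenated.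
- The enabling feature is ring B itself. With O1 taken out, C2, C3, C3a and C7a form a cyclobutanone fused to ring A. Such a ketone is the [2+2] adduct of a two-carbon ketene equivalent with a cyclohexene whose double bond is C3a=C7a.
- A suprafacial cycloaddition would create both stereocentres at once and cis. Oxygen insertion on the more substituted side of the ketone would then return exactly the lactone of 24.

## Retrosynthesis

**24 ⇒ 23.** Only the C6=C7 π bond is removed; no σ bond is cut. The alternative is to carry the enone with its allylic carboxylate through metal-mediated steps, which invites reductive or base-induced loss of O1, so the saturated keto lactone 23 is the safer precursor. The step is regiochemically unambiguous, because of the two α-carbons only C6 has a hydrogen-bearing β-neighbour. The forward reaction must dehydrogenate a ketone without base and without touching three alkenes.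

**23 ⇒ 22.** The C5 carbonyl is masked as its ethylene ketal. This costs one step. In return, a single protecting group shields C5 from triflic anhydride, peracid, hydrogenation, phosphonium chemistry and an organozinc, and adds no stereocentre, as a protected C5 carbinol would. The forward hydrolysis must be mild enough for the polyene.

**22 ⇒ 13 + 20.** The C1′–C2′ bond is cut.

- Cutting C3a–C1′ is unattractive. C3a is β to both carbonyl groups and cannot be alkylated as an enolate, and an allyl-metal conjugate addition would scramble the allyl termini.
- Cutting C2′=C3′ by olefination gives poor E control for a trisubstituted alkene.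
- The chosen cut moves the geometry problem into the separate fragment 20 and leaves the small bicyclic iodide 13.
- The organozinc 21 derived from 13 has no β-hydrogen, so the usual weakness of sp3–sp2 coupling is absent. The coupling must retain the alkene geometry and tolerate the lactone and the ketal.

**20 ⇒ 18 ⇒ 17 ⇒ 14 + 15.**

- The C3′–CH3 and C2′–I bonds of 20 are traced to syn-carbometallation of the terminal alkyne 18 through alane 19, which fixes E geometry mechanistically.
- Alkyne 18 comes from silane 17.
- The C4′–C5′ bond of 17 is made from the lithiated propyne 16 (from 14) and geranyl bromide 15. Both are commercial, and the existing E alkene of 15 is not touched.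

**13 ⇒ 12 ⇒ 11.** The C1′–I bond is exchanged for C1′–OH and then for C1′–OBn. An iodide could not pass through a peracid step, and a free hydroxyl could not pass through the cycloaddition. A benzyl ether is chosen because it leaves under neutral hydrogenolysis. Fluoride or base would expose an alkoxide next to the lactone and invite acyl migration from O1 to the primary oxygen.

**11 ⇒ 9 (key disconnection).**

- O1 is excised: the O1–C7a and O1–C2 bonds are replaced by a C2–C7a bond, which contracts ring B to the cyclobutanone 9.
- Lactonisation of a C7a hydroxy acid is the neighbouring cut, but it leaves C3a and C7a to be set separately.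
- The ring contraction ties both centres into one four-membered ring that can only be cis-fused.
- The precursor has one heteroatom fewer and is a direct cycloadduct.
- The forward Baeyer–Villiger reaction (through adduct 10) must let C7a migrate rather than C3, with retention.
- It must also meet no alkene, which is why the chain is still absent.

**9 ⇒ 4 + 6, and 6 ⇒ 5.**

- The C2–C7a and C3–C3a bonds are cut, giving the achiral alkene 4 and a two-carbon unit delivered as the keteniminium salt 7 from acetamide 6. Hydrolysis of the iminium salt 8 then releases the ketone.
- A keteniminium ion is preferred to dichloroketene because it needs no dechlorination and can carry a cleavable C2-symmetric amine (5) as the source of absolute configuration.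
- No ketene equivalent could tell C3a=C7a from the farnesyl alkenes, so the chain is cut back to C1′ bearing a benzyloxy group.
- The forward step needs three things: regiochemistry (central carbon to C7a), face selectivity, and tolerance of the ether and the ketal.

**4 ⇒ 3 ⇒ 2 ⇒ 1.**

- The benzyl group is removed (3), and the ketal is traced to the enol ether of the 1,4-diene 2.
- Diene 2 is the Birch product of 3-methoxybenzyl alcohol 1.
- The meta relationship of the two donor substituents in 1 places the surviving alkene exactly at C3a=C7a, with the masked ketone at C5.
- The same alkene could be built from a saturated six-membered ketone by enol triflate formation and carbonylation. That would depend on regioselective enolisation next to a β-ketal, which can also eliminate, and it would take one step more.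

## Roads not taken

**Alternative 1:**

- **Cut and key step.** The cut runs through ring A at C3a–C4 and C5–C6 and treats the ring as the remnant of a Diels–Alder adduct of an ortho-quinone ketal. The phenol acid A1 would be oxidised by a preformed chiral aryliodine diacetate, ArI(OAc)2 (trivalent iodine), to the spiro-lactone masked o-benzoquinone A2. This is trapped in the same flask by the silyl vinyl ether A3 to give the bicyclo[2.2.2]octenone A4.
- **Merits.** The chain is attached to a flat aromatic by ordinary phenol chemistry. The cycloaddition is polarity-matched: the nucleophilic CH2 of A3 meets the electrophilic diene terminus that becomes C3a. Two C–C bonds, the quaternary centre and the C5 oxygen arise in one operation.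
- **Weak point: the oxidant.** An electrophilic oxidant meets three electron-rich alkenes, and the C2′=C3′ alkene sits one CH2 away from the ring carbon that becomes cationic, so cation–olefin side reactions are structurally invited.
- **Weak point: stereocontrol.** All absolute stereocontrol rests on a mixed acyl/alkyl ketal carbon. It is set in a six-membered closure that lies further from known enantioselective dearomatising spirolactonisations than a five-membered closure would. That centre must then bias the diene faces through the small difference between O-alkyl and O-acyl.
- **Weak point: the diene terminus.** It is fully substituted, so self-dimerisation of A2 competes.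
- **Weak point: after the key step.** A4 has one bridge too many. The bicycle must be reopened, the six-membered dioxanone exchanged for the five-membered lactone, the silyl ether oxidised and the alkene brought into conjugation. Several of the new stereocentres are erased in the process.
- **Comparison.** This road is more convergent and needs no late sp3–sp2 coupling. The chosen plan offers three things in return. Its oxidation meets no alkene. Its two stereocentres are formed directly in their final relationship. Its downstream steps are all of known type.

**Alternative 2:**

- **Cut and key step.** The cut is C3–C3a. The enantioenriched hydroxy enone A5 is esterified to the methyl malonate A6. Cs2CO3 generates the malonate enolate, which adds 5-exo-trig to C3a and closes ring B to give A7.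
- **End game.** A Krapcho dealkoxycarbonylation of A7 would give 23 itself, and the final dehydrogenation would be the one used here.
- **Merits.** The chain is present from the start. Only one easily addressed carbinol centre has to be bought. The tether forces delivery to the face of O1, so cis fusion and the quaternary centre follow from C7a. The route is clearly shorter than the chosen one.
- **Weak point: acidity in A6.** C7a–H is γ to the enone, so dienolate formation would racemise the controlling centre.
- **Weak point: C1′.** The C1′ hydrogens are both γ to the enone and allylic to C2′=C3′. Base-induced drift of the double bond into the chain is therefore a likely diversion.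
- **Weak point: the Michael addition.** Addition to a β,β-disubstituted enone that builds a quaternary centre is reversible.
- **Weak point: access to A5.** Making A5 as a single enantiomer with a skipped-diene substituent is a project of its own.
- **Weak point: the Krapcho step.** It needs hot halide in a dipolar solvent in the presence of a lactone.
- **Comparison.** On step count and convergence this road is better. The chosen plan offers three things in return. No base-sensitive γ-acyloxy enone exists before the last step. Both centres are fixed irreversibly in a kinetically controlled cycloaddition. No reagent strong enough to isomerise the alkenes acts once the chain is in place.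

**Alternative 3:**

- **Cut and key step.** The cuts are C7a–O1 and C5–O. The diene acid A8 is treated with catalytic Pd(OAc)2 and a quinone reoxidant in acetone–acetic acid. Divalent palladium activates the diene, the tethered carboxylate attacks C7a, and acetate attacks the resulting π-allyl unit at C5 to give A9.
- **End game.** Two functional-group steps (acetate cleavage, allylic oxidation) would then lead to 24.
- **Merits.** This is the most direct end game of all. Both oxygens are placed in one catalytic step, and the C6=C7 alkene is left exactly where it is needed. The tether enforces the cis lactone, and the reaction type is well established for cyclohexadienylacetic acids.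
- **Weak point: the quaternary centre.** The difficulty is only displaced. The sole stereocentre of A8 is the quaternary carbon, which must be distinguished by the difference between a ring CH2 and a ring CH=. No obvious asymmetric entry exists. A degenerate 1,5-hydrogen shift in the diene would exchange those two ring positions and so racemise it on heating.
- **Weak point: the polyene.** Divalent palladium with an oxidant and acetic acid meets three further alkenes, with C2′=C3′ held close to the π-allyl intermediate. Competing coordination, insertion or allylic oxidation must be expected.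
- **Weak point: wasted stereochemistry.** The C5 stereocentre is made only to be destroyed.
- **Comparison.** In redox economy and brevity after the key step this road is superior. The chosen plan offers in return a defined origin for the configuration of C3a and the absence of the polyene from every electrophilic or oxidising step except the last.

Key step: step 6

Assumption: the auxiliary is used as the enantiomer that steers the cycloaddition to the alkene face that gives (1R,6R)-9; the sense of induction has to be confirmed on 9, and both antipodes of the auxiliary are equally available.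

## Steps

Step 1
Reactants: 1 3-methoxybenzyl alcohol
Product: 2 (5-methoxycyclohexa-1,4-dien-1-yl)methanol
Conditions: Li, NH3(l), t-BuOH, THF, −78 to −33 °C
Reagents that add atoms: none
Why: Birch reduction; both donor substituents (OMe and the CH2O arm, present as its lithium alkoxide and therefore reluctant to undergo benzylic C–O cleavage) end up on the two remaining double bonds, so the future C3a=C7a alkene and the masked C5 ketone are placed by the meta pattern of 1.

Step 2
Reactants: 2 (5-methoxycyclohexa-1,4-dien-1-yl)methanol
Product: 3 (1,4-dioxaspiro[4.5]dec-7-en-7-yl)methanol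
Conditions: HOCH2CH2OH, PPTS (cat.), CH2Cl2, 0 °C to rt
Reagents that add atoms: ethylene glycol, OCCO
Why: Acid-catalysed acetal exchange of an enol ether, the standard conversion of Birch dihydroanisoles into β,γ-unsaturated ketals; protonation gives an oxocarbenium ion that the diol captures, no free ketone is formed, and the trisubstituted alkene therefore has no drive to move into conjugation.

Step 3
Reactants: 3 (1,4-dioxaspiro[4.5]dec-7-en-7-yl)methanol
Product: 4 7-[(benzyloxy)methyl]-1,4-dioxaspiro[4.5]dec-7-ene
Conditions: NaH, BnBr, n-Bu4NI (cat.), THF, 0 °C to rt
Reagents that add atoms: benzyl bromide, BrCc1ccccc1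
Why: Williamson ether synthesis on a primary allylic alcohol; the ketal and the alkene are inert to base.

Step 4
Reactants: 5 trans-2,5-dimethylpyrrolidine
Product: 6 1-(trans-2,5-dimethylpyrrolidin-1-yl)ethan-1-one
Conditions: Ac2O, Et3N, DMAP (cat.), CH2Cl2, 0 °C to rt
Reagents that add atoms: acetic anhydride, CC(=O)OC(C)=O
Why: Simple N-acetylation of a secondary amine; the two stereocentres of the auxiliary are not involved.

Step 5
Reactants: 6 1-(trans-2,5-dimethylpyrrolidin-1-yl)ethan-1-one (enantiomer giving (1R,6R)-9); 4 7-[(benzyloxy)methyl]-1,4-dioxaspiro[4.5]dec-7-ene
Product: 9 (1R,6R)-1-[(benzyloxy)methyl]spiro[bicyclo[4.2.0]octane-3,2'-[1,3]dioxolan]-7-one, via keteniminium triflate 7 (not isolated), via cyclobutaniminium triflate 8 (not isolated)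
Conditions: Tf2O, 2,4,6-collidine, ClCH2CH2Cl, −20 to 80 °C; then sat. aq NaHCO3, CH2Cl2, 40 °C
Reagents that add atoms: water, O; triflic anhydride, O=S(=O)(OS(=O)(=O)C(F)(F)F)C(F)(F)F (counter-ion of 7 and 8 only)
Why: Keteniminium–alkene [2+2] cycloaddition after amide activation; the electrophilic central carbon of 7 bonds to the less substituted C7a and the CH2 terminus closes on the developing tertiary cation at C3a on the same face, which fixes regiochemistry and cis fusion, and allyl benzyl ethers are established partners for ketene-type [2+2] reactions. The C2-symmetric pyrrolidine makes both faces of the cumulene equivalent while its methyl groups discriminate between the enantiotopic faces of 4, so C3a and C7a (C1 and C6 of 9) are set together under auxiliary control. Bicarbonate hydrolysis of 8 releases the ketone and the amine and spares the ketal.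

Step 6
Reactants: 9 (1R,6R)-1-[(benzyloxy)methyl]spiro[bicyclo[4.2.0]octane-3,2'-[1,3]dioxolan]-7-one
Product: 11 (3aR,7aR)-3a-[(benzyloxy)methyl]-5,5-(ethylenedioxy)hexahydro-1-benzofuran-2(3H)-one, via Criegee adduct 10 (not isolated)
Conditions: m-CPBA, NaHCO3, CH2Cl2, 0 °C to rt
Reagents that add atoms: m-chloroperbenzoic acid, OOC(=O)c1cccc(Cl)c1
Why: Baeyer–Villiger oxidation of a strained ring-fused cyclobutanone, a long-established route to γ-butyrolactones. The peracid adds to the C2 carbonyl (readily, because rehybridisation to sp3 relieves angle strain) to give the Criegee adduct 10, and one α-carbon then shifts from C2 to the proximal peroxide oxygen while 3-chlorobenzoate departs. Ring B is therefore closed not by a cyclisation but by a 1,2-shift that expands the four-membered ring C2–C3–C3a–C7a to the five-membered ring O1–C2–C3–C3a–C7a, with O1–C7a and O1–C2 formed in place of C2–C7a. The selectivity required is migration of C7a rather than C3: C7a is secondary and carries the partial positive charge of the transition state better than the primary C3, and because both hang on the same quaternary C3a the inductive pull of the benzyloxymethyl and ketal groups acts on both alike and should not reverse the order. No stereocentre is created; the shift proceeds with retention at C7a, so the (1R,6R) cis fusion of 9 is copied into (3aR,7aR)-11, and C3a is untouched. Chemoselectivity comes from the substrate, which holds no alkene at this stage, a benzyl ether that is inert to the peracid at this temperature, and a ketal that solid NaHCO3 shields from 3-chlorobenzoic acid.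

Step 7
Reactants: 11 (3aR,7aR)-3a-[(benzyloxy)methyl]-5,5-(ethylenedioxy)hexahydro-1-benzofuran-2(3H)-one
Product: 12 (3aR,7aR)-5,5-(ethylenedioxy)-3a-(hydroxymethyl)hexahydro-1-benzofuran-2(3H)-one
Conditions: H2 (1 atm), Pd/C, EtOAc, rt
Reagents that add atoms: none
Why: Catalytic hydrogenolysis of a benzyl ether; the neutral medium is chosen because acid or alkoxide could move the acyl group from O1 to the new primary hydroxyl, and nothing else in 11 is reducible.

Step 8
Reactants: 12 (3aR,7aR)-5,5-(ethylenedioxy)-3a-(hydroxymethyl)hexahydro-1-benzofuran-2(3H)-one
Product: 13 (3aS,7aR)-5,5-(ethylenedioxy)-3a-(iodomethyl)hexahydro-1-benzofuran-2(3H)-one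
Conditions: PPh3, I2, imidazole, toluene, rt (reagent preformed, 12 added last), then 80 °C
Reagents that add atoms: iodine, [I][I]
Why: Garegg–Samuelsson (Appel-type) iodination; the preformed iodophosphonium reagent captures the primary hydroxyl at room temperature, forestalling acyl migration, and iodide displaces Ph3PO on heating, a slow but well-known process at neopentyl carbons. Should the lactone carbonyl participate, iodide is expected to reopen the cation at the primary C1′ rather than at the secondary, more hindered C7a, giving the same product (the descriptor at C3a changes only because iodine alters the priorities).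

Step 9
Reactants: 14 1-(trimethylsilyl)propyne; 15 geranyl bromide
Product: 17 [(5E)-6,10-dimethylundeca-5,9-dien-1-yn-1-yl]trimethylsilane, via lithiated silylpropyne 16 (not isolated)
Conditions: 14, n-BuLi, THF, −78 to −20 °C; then 15, −78 °C to rt
Reagents that add atoms: n-butyllithium, [Li]CCCC (lithium of 16 only)
Why: Propargylic lithiation and SN2 alkylation with a primary allylic bromide, a standard way to 1,5-enynes; the silyl group directs reaction to the propargylic terminus and the E alkene of 15 is not involved.

Step 10
Reactants: 17 [(5E)-6,10-dimethylundeca-5,9-dien-1-yn-1-yl]trimethylsilane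
Product: 18 (5E)-6,10-dimethylundeca-5,9-dien-1-yne
Conditions: K2CO3, MeOH, rt
Reagents that add atoms: none
Why: Base-catalysed protodesilylation of an alkynylsilane; the alkenes are inert.

Step 11
Reactants: 18 (5E)-6,10-dimethylundeca-5,9-dien-1-yne
Product: 20 (1E,5E)-1-iodo-2,6,10-trimethylundeca-1,5,9-triene, via alkenylalane 19 (not isolated)
Conditions: AlMe3, Cp2ZrCl2 (25 mol %), CH2Cl2, 0 °C to rt; then I2, THF, −30 °C
Reagents that add atoms: trimethylaluminium, C[Al](C)C; iodine, [I][I]
Why: Zirconium-catalysed Negishi carboalumination adds methyl and aluminium syn across the terminal alkyne with methyl at the internal carbon, and iodinolysis of the C–Al bond occurs with retention, so the E geometry of the future C2′=C3′ alkene is fixed mechanistically; isolated trisubstituted alkenes do not react.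

Step 12
Reactants: 13 (3aS,7aR)-5,5-(ethylenedioxy)-3a-(iodomethyl)hexahydro-1-benzofuran-2(3H)-one; 20 (1E,5E)-1-iodo-2,6,10-trimethylundeca-1,5,9-triene
Product: 22 (3aR,7aR)-5,5-(ethylenedioxy)-3a-[(2E,6E)-3,7,11-trimethyldodeca-2,6,10-trien-1-yl]hexahydro-1-benzofuran-2(3H)-one, via alkylzinc iodide 21 (not isolated)
Conditions: 13, Zn dust (activated with BrCH2CH2Br/Me3SiCl), LiCl, THF, 50 °C; then 20, Pd(PPh3)4 (5 mol %), THF, 50 °C
Reagents that add atoms: zinc, [Zn] (in 21 only)
Why: Direct insertion of LiCl-activated zinc into a primary C–I bond tolerates lactone and ketal, and 21 has no β-hydrogen because C3a is quaternary, so the Negishi coupling cannot be diverted by β-hydride elimination. Oxidative addition of 20 to zerovalent palladium and reductive elimination both proceed with retention, so the E geometry is carried into the completed farnesyl chain.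

Step 13
Reactants: 22 (3aR,7aR)-5,5-(ethylenedioxy)-3a-[(2E,6E)-3,7,11-trimethyldodeca-2,6,10-trien-1-yl]hexahydro-1-benzofuran-2(3H)-one
Product: 23 (3aR,7aR)-3a-[(2E,6E)-3,7,11-trimethyldodeca-2,6,10-trien-1-yl]hexahydro-1-benzofuran-2,5-dione
Conditions: PPTS, acetone–H2O, 55 °C
Reagents that add atoms: water, O
Why: Mild acid-catalysed ketal hydrolysis; PPTS is too weak to protonate the trisubstituted alkenes or open the lactone, and no stereocentre is α to the liberated ketone.

Step 14
Reactants: 23 (3aR,7aR)-3a-[(2E,6E)-3,7,11-trimethyldodeca-2,6,10-trien-1-yl]hexahydro-1-benzofuran-2,5-dione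
Product: 24 (3aR,7aR)-3a-[(2E,6E)-3,7,11-trimethyldodeca-2,6,10-trien-1-yl]-3a,7a-dihydro-1-benzofuran-2,5(3H,4H)-dione
Conditions: 2-iodoxybenzoic acid (IBX, 2.5 equiv), DMSO, 65 °C
Reagents that add atoms: none
Why: IBX dehydrogenation of a ketone (enolisation, capture by pentavalent iodine, loss of the β-hydrogen). Only the C6/C7 pair offers both an α- and a β-hydrogen because C3a is quaternary, so a single regioisomer is possible and no dienone can form; the medium is not basic, which protects C7a, and isolated trisubstituted alkenes are normally left alone.

## Compound list

1 | 3-methoxybenzyl alcohol | COc1cccc(CO)c1 | starting material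
2 | (5-methoxycyclohexa-1,4-dien-1-yl)methanol | COC1=CCC=C(CO)C1 | intermediate
3 | (1,4-dioxaspiro[4.5]dec-7-en-7-yl)methanol | OCC1=CCCC2(C1)OCCO2 | intermediate
4 | 7-[(benzyloxy)methyl]-1,4-dioxaspiro[4.5]dec-7-ene | c1ccccc1COCC1=CCCC2(C1)OCCO2 | intermediate
5 | trans-2,5-dimethylpyrrolidine (one enantiomer; structures 5–8 do not show the hand of the auxiliary) | CC1CCC(C)N1 | starting material
6 | 1-(trans-2,5-dimethylpyrrolidin-1-yl)ethan-1-one | CC1CCC(C)N1C(C)=O | intermediate
7 | trans-1-ethenylidene-2,5-dimethylpyrrolidin-1-ium triflate (keteniminium triflate) | CC1CCC(C)[N+]1=C=C.[O-]S(=O)(=O)C(F)(F)F | intermediate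
8 | 1-{(1R,6R)-1-[(benzyloxy)methyl]spiro[bicyclo[4.2.0]octane-3,2'-[1,3]dioxolan]-7-ylidene}-trans-2,5-dimethylpyrrolidin-1-ium triflate (cyclobutaniminium triflate) | c1ccccc1COC[C@]12CC3(OCCO3)CC[C@H]1C(=[N+]4C(C)CCC4C)C2.[O-]S(=O)(=O)C(F)(F)F | intermediate
9 | (1R,6R)-1-[(benzyloxy)methyl]spiro[bicyclo[4.2.0]octane-3,2'-[1,3]dioxolan]-7-one | c1ccccc1COC[C@]12CC3(OCCO3)CC[C@H]1C(=O)C2 | intermediate
10 | Criegee adduct of 9: 7-hydroxy-7-(3-chlorobenzoylperoxy) derivative, configuration at C2 not defined | c1ccccc1COC[C@]12CC3(OCCO3)CC[C@H]1C(O)(OOC(=O)c4cccc(Cl)c4)C2 | intermediate
11 | (3aR,7aR)-3a-[(benzyloxy)methyl]-5,5-(ethylenedioxy)hexahydro-1-benzofuran-2(3H)-one | c1ccccc1COC[C@]12CC3(OCCO3)CC[C@H]1OC(=O)C2 | intermediate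
12 | (3aR,7aR)-5,5-(ethylenedioxy)-3a-(hydroxymethyl)hexahydro-1-benzofuran-2(3H)-one | OC[C@]12CC3(OCCO3)CC[C@H]1OC(=O)C2 | intermediate
13 | (3aS,7aR)-5,5-(ethylenedioxy)-3a-(iodomethyl)hexahydro-1-benzofuran-2(3H)-one | IC[C@]12CC3(OCCO3)CC[C@H]1OC(=O)C2 | intermediate
14 | 1-(trimethylsilyl)propyne | CC#C[Si](C)(C)C | starting material
15 | geranyl bromide, (2E)-1-bromo-3,7-dimethylocta-2,6-diene | CC(C)=CCC/C(C)=C/CBr | starting material
16 | [3-(trimethylsilyl)prop-2-yn-1-yl]lithium | [Li]CC#C[Si](C)(C)C | intermediate
17 | [(5E)-6,10-dimethylundeca-5,9-dien-1-yn-1-yl]trimethylsilane | CC(C)=CCC/C(C)=C/CCC#C[Si](C)(C)C | intermediate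
18 | (5E)-6,10-dimethylundeca-5,9-dien-1-yne | CC(C)=CCC/C(C)=C/CCC#C | intermediate
19 | dimethyl[(1E,5E)-2,6,10-trimethylundeca-1,5,9-trien-1-yl]alane | CC(C)=CCC/C(C)=C/CC/C(C)=C/[Al](C)C | intermediate
20 | (1E,5E)-1-iodo-2,6,10-trimethylundeca-1,5,9-triene | CC(C)=CCC/C(C)=C/CC/C(C)=C/I | intermediate
21 | alkylzinc iodide, the C1′–ZnI analogue of 13 | I[Zn]C[C@]12CC3(OCCO3)CC[C@H]1OC(=O)C2 | intermediate
22 | (3aR,7aR)-5,5-(ethylenedioxy)-3a-[(2E,6E)-3,7,11-trimethyldodeca-2,6,10-trien-1-yl]hexahydro-1-benzofuran-2(3H)-one | CC(C)=CCC/C(C)=C/CC/C(C)=C/C[C@]12CC3(OCCO3)CC[C@H]1OC(=O)C2 | intermediate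
23 | (3aR,7aR)-3a-[(2E,6E)-3,7,11-trimethyldodeca-2,6,10-trien-1-yl]hexahydro-1-benzofuran-2,5-dione | CC(C)=CCC/C(C)=C/CC/C(C)=C/C[C@]12CC(=O)CC[C@H]1OC(=O)C2 | intermediate
24 | (3aR,7aR)-3a-[(2E,6E)-3,7,11-trimethyldodeca-2,6,10-trien-1-yl]-3a,7a-dihydro-1-benzofuran-2,5(3H,4H)-dione (CNP0400313.1) | CC(C)=CCC/C(C)=C/CC/C(C)=C/C[C@]12CC(=O)C=C[C@H]1OC(=O)C2 | target

## Step count and risks

Total step count: 14. Longest linear sequence: 10 steps (1, 2, 3, 5, 6, 7, 8, 12, 13, 14). The side-chain branch (9, 10, 11) and the auxiliary step (4) run in parallel.

**Step 6 (key step).**

- **What may go wrong.** The most likely failure is incomplete regioselectivity, that is, some migration of C3. Both α-carbons are attached to the same crowded quaternary carbon, and the alignment that C7a needs in the Criegee adduct may be disfavoured on the concave face of the bicycle. A second danger is acid-induced loss of the ketal if buffering is insufficient.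
- **Fallback.** It sets out from 9 and returns at 11, and it replaces the peracid by a photochemical ring expansion.
  - Irradiation of 9 (λ ≥ 300 nm, Pyrex, aqueous MeCN) cleaves the weaker C2–C7a bond.
  - The acyl–alkyl biradical recloses through oxygen to an oxacarbene with retention at C7a.
  - Water adds to the carbene to give the lactol (3aS,7aR)-3a-[(benzyloxy)methyl]-5,5-(ethylenedioxy)octahydro-1-benzofuran-2-ol F1 (anomers).
  - Oxidation of F1 with TEMPO/PhI(OAc)2 gives 11.
  - Regiochemistry is then governed by radical stability rather than by migratory aptitude.

**Step 5.**

- **What may go wrong.**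
  - Conversion may be low, because the allylic ether and the ketal withdraw electron density from the carbon that must carry the positive charge.
  - An ether or ketal oxygen may capture the cumulene, followed by a Bellus–Claisen-type shift or ketal opening.
  - Facial selectivity may be poor, because the parent keteniminium ion has no substituent on its CH2 terminus to fix the orientation of the alkene against the auxiliary.
- **Fallback.** It sets out from 4 and returns at 9.
  - Dichloroketene (Cl3CCOCl, Zn–Cu couple, Et2O–DME) is smaller and more reactive, follows the same regiochemical rule and is routinely used on allyl benzyl ethers.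
  - It should give the racemic cis-fused 1-[(benzyloxy)methyl]-8,8-dichlorospiro[bicyclo[4.2.0]octane-3,2'-[1,3]dioxolan]-7-one F2.
  - Reductive dechlorination (Zn, NH4Cl, MeOH) gives the racemic ketone.
  - Preparative chromatography on a chiral stationary phase separates 9 from its mirror image, the (1S,6S)-ketone F3.
  - The price is one more step and the loss of half the material.

**Step 8.**

- **What may go wrong.** The danger is acyl migration from O1 to the primary hydroxyl of 12 before activation, catalysed by warm imidazole. It is combined with very slow displacement at the neopentyl carbon, which leaves time for participation by the lactone carbonyl.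
- **Fallback.** It sets out from 9 and returns at 13. The order of events changes so that no lactone is present when the halide is made.
  - Hydrogenolysis of 9 (H2, Pd/C, EtOAc) gives (1R,6R)-1-(hydroxymethyl)spiro[bicyclo[4.2.0]octane-3,2'-[1,3]dioxolan]-7-one F4.
  - The same phosphonium iodination converts F4 into (1R,6R)-1-(iodomethyl)spiro[bicyclo[4.2.0]octane-3,2'-[1,3]dioxolan]-7-one F5.
  - The ring expansion is then carried out with alkaline hydrogen peroxide (H2O2, NaOH, THF–MeOH, 0 °C, then a buffered acid quench). This nucleophilic oxidant attacks strained cyclobutanones but does not oxidise an alkyl iodide and cannot displace it at a neopentyl carbon. The product is 13.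

**Step 12.**

- **What may go wrong.** Zinc insertion may be sluggish and transmetallation of the hindered neopentyl zinc reagent slow, so that protodemetallation and homocoupling of 20 gain ground. Loss of the carboxylate by 1,3-elimination from 21 is a lesser concern.
- **Fallback.** It sets out from 13 and 20 and returns at 22, with the polarity of the partners reversed.
  - Halogen–lithium exchange of 20 (t-BuLi, Et2O, −78 °C) followed by ZnCl2 gives [(1E,5E)-2,6,10-trimethylundeca-1,5,9-trien-1-yl]zinc chloride F6.
  - F6 is coupled with 13 under nickel catalysis (NiCl2(dme), a pybox or bipyridine ligand, THF–DMA, rt).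
  - C1′ then reacts as a radical generated by low-valent nickel, which is insensitive to neopentyl hindrance, and no organometallic has to be formed next to the lactone.

**Step 14.**

- **What may go wrong.** Oxidative damage to the polyene (allylic or single-electron oxidation at 65 °C) may occur. Enolisation towards C4 is unproductive and may stall conversion or lead to α-oxygenation.
- **Fallback.** It sets out from 23 and returns at 24 by a two-stage Saegusa–Ito sequence.
  - Kinetic deprotonation at the less hindered C6 (LiN(SiMe3)2, Me3SiCl, THF, −78 °C; the ketone is more acidic than the lactone) gives the silyl enol ether (3aR,7aR)-3a-[(2E,6E)-farnesyl]-5-(trimethylsilyloxy)-3a,4,7,7a-tetrahydro-1-benzofuran-2(3H)-one F7.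
  - Pd(OAc)2 in MeCN at rt converts F7 into 24 through an oxa-π-allyl complex of divalent palladium and β-hydride elimination from C7.
  - Any C4 regioisomer of the enol ether cannot eliminate and simply returns 23.

## Further compounds

F1 | step 6 | (3aS,7aR)-3a-[(benzyloxy)methyl]-5,5-(ethylenedioxy)octahydro-1-benzofuran-2-ol (lactol, anomers) | c1ccccc1COC[C@]12CC3(OCCO3)CC[C@H]1OC(O)C2
F2 | step 5 | (±)-cis-1-[(benzyloxy)methyl]-8,8-dichlorospiro[bicyclo[4.2.0]octane-3,2'-[1,3]dioxolan]-7-one (racemic, one enantiomer drawn) | c1ccccc1COC[C@]12CC3(OCCO3)CC[C@H]1C(=O)C2(Cl)Cl
F3 | step 5 | (1S,6S)-1-[(benzyloxy)methyl]spiro[bicyclo[4.2.0]octane-3,2'-[1,3]dioxolan]-7-one (enantiomer of 9) | c1ccccc1COC[C@@]12CC3(OCCO3)CC[C@@H]1C(=O)C2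
F4 | step 8 | (1R,6R)-1-(hydroxymethyl)spiro[bicyclo[4.2.0]octane-3,2'-[1,3]dioxolan]-7-one | OC[C@]12CC3(OCCO3)CC[C@H]1C(=O)C2
F5 | step 8 | (1R,6R)-1-(iodomethyl)spiro[bicyclo[4.2.0]octane-3,2'-[1,3]dioxolan]-7-one | IC[C@]12CC3(OCCO3)CC[C@H]1C(=O)C2
F6 | step 12 | [(1E,5E)-2,6,10-trimethylundeca-1,5,9-trien-1-yl]zinc chloride | CC(C)=CCC/C(C)=C/CC/C(C)=C/[Zn]Cl
F7 | step 14 | (3aR,7aR)-3a-[(2E,6E)-3,7,11-trimethyldodeca-2,6,10-trien-1-yl]-5-(trimethylsilyloxy)-3a,4,7,7a-tetrahydro-1-benzofuran-2(3H)-one | CC(C)=CCC/C(C)=C/CC/C(C)=C/C[C@]12CC(O[Si](C)(C)C)=CC[C@H]1OC(=O)C2
A1 | alternative 1 | 3-{2-[(2E,6E)-3,7,11-trimethyldodeca-2,6,10-trien-1-yl]-6-hydroxyphenoxy}propanoic acid | CC(C)=CCC/C(C)=C/CC/C(C)=C/Cc1cccc(O)c1OCCC(=O)O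
A2 | alternative 1 | spiro-lactone masked o-benzoquinone (5-farnesylcyclohexa-2,4-dienone spiro-fused at C6 to a 1,3-dioxan-4-one) | CC(C)=CCC/C(C)=C/CC/C(C)=C/CC1=CC=CC(=O)[C@@]12OCCC(=O)O2
A3 | alternative 1 | tert-butyldimethylsilyl vinyl ether | C=CO[Si](C)(C)C(C)(C)C
A4 | alternative 1 | bridgehead-farnesyl 7-(tert-butyldimethylsilyloxy)bicyclo[2.2.2]oct-5-en-2-one spiro-fused at C3 to a 1,3-dioxan-4-one | CC(C)=CCC/C(C)=C/CC/C(C)=C/C[C@]12C=C[C@H](C(=O)[C@@]13OCCC(=O)O3)[C@@H](O[Si](C)(C)C(C)(C)C)C2
A5 | alternative 2 | (R)-4-hydroxy-3-[(2E,6E)-3,7,11-trimethyldodeca-2,6,10-trien-1-yl]cyclohex-2-en-1-one | CC(C)=CCC/C(C)=C/CC/C(C)=C/CC1=CC(=O)CC[C@H]1O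
A6 | alternative 2 | methyl (R)-2-farnesyl-4-oxocyclohex-2-en-1-yl malonate | CC(C)=CCC/C(C)=C/CC/C(C)=C/CC1=CC(=O)CC[C@H]1OC(=O)CC(=O)OC
A7 | alternative 2 | methyl (3aR,7aR)-3a-farnesyl-2,5-dioxooctahydrobenzofuran-3-carboxylate (C3 epimers) | CC(C)=CCC/C(C)=C/CC/C(C)=C/C[C@]12CC(=O)CC[C@H]1OC(=O)C2C(=O)OC
A8 | alternative 3 | (S)-2-{1-[(2E,6E)-3,7,11-trimethyldodeca-2,6,10-trien-1-yl]cyclohexa-2,4-dien-1-yl}acetic acid | CC(C)=CCC/C(C)=C/CC/C(C)=C/C[C@]1(CC(=O)O)CC=CC=C1
A9 | alternative 3 | (3aR,5S,7aR)-5-acetoxy-3a-farnesyl-3,3a,4,5-tetrahydrobenzofuran-2(7aH)-one (acetate trans to O1) | CC(C)=CCC/C(C)=C/CC/C(C)=C/C[C@]12C[C@H](OC(C)=O)C=C[C@H]1OC(=O)C2
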